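The earlier runs and the new flask are calculated with made-up constants, noise included.

Late in the delta run the target readings had stopped climbing, at 3.6%, 2.7% and 3.0%, while the solid substrate kept falling, so I began from that late picture and drew the zeta curve back to its start.

| flask | solid substrate | reagent | remark | time |
|---|---|---|---|---|
| zeta | 0.20 mM | 0.80 mM | the very flask that is asked about, followed so far |  |
| delta | 0.30 mM | 0.80 mM | run made earlier |  |
| flask | 0.20 mM | 0.800 mM |  | 4.0 min |

zeta run (percent of the solid substrate charged)

| time / s | solid substrate / % | target / % |
|---|---|---|
| 10.0 | 98.4 | 0.9 |
| 15.0 | 98.6 | 0.5 |
| 25.0 | 97.9 | 1.4 |
| 50.0 | 95.2 | 2.0 |
| 90.0 | 91.2 | 3.6 |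

delta run (percent of the solid substrate charged)

| time / min | solid substrate / % | target / % |
|---|---|---|
| 0.833 | 96.4 | 1.3 |
| 1.50 | 94.0 | 2.8 |
| 2.50 | 90.5 | 3.6 |
| 3.00 | 88.8 | 2.7 |
| 4.00 | 84.4 | 3.0 |

(scatter of a reading: 0.3 percentage points)

- as a solid, counted per litre of solution: solid substrate
- at the start none of the solid substrate is in solution
- what has only dissolved of solid substrate counts as not reacted
- the reaction counts as stopped when no species that holds the solid substrate changes by six tenths of a point or more over the second half of the time

* at 4.0 min, what has stopped the reaction, if anything has (for what has run out or reacted, a solid counts together with what of it has only dissolved) (it is still moving / the reagent has run out first / all of the solid substrate has reacted / forward and back rates have come level)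
* part of the solid substrate that has turned into other species by 4.0 min (what has only dissolved does not count)
* amount of target at 4.0 min, in percent of the solid substrate charged
* amount of over-reaction product at 4.0 min, in percent of the solid substrate charged
* amount of target if the flask were left three thousand times as long, in percent of the solid substrate charged

I drew the solid's line first. The delta run lost 0.0117 mM/min of solid over 4.00 min, and the zeta run, with less solid charged, lost 0.0117 mM/min over 1.5 min. These slopes matched although the charges differed, so I took one feed for both runs.

For zeta, the charge divided by that feed gave 17.1 min, which I called the emptying time. The solid in zeta should therefore fall in a straight line, and 4.0 min is a quarter of the emptying time. That put the loss of solid, which I took as conversion, at 23.4%, with solid remaining and the reaction moving.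

Target came next. Its late readings in delta averaged 0.009300 mM. Counting the whole feed as passing through target, this level divided by the feed gave a lifetime of 0.795 min, which marks the knee of the curve. Since that lifetime is shorter than 4.0 min, I expected zeta to have reached the same level, 4.65% of its charge. I put the rest of the conversion beyond target. Once the solid was gone, after the emptying time, I expected target to lose its feed and fade, since its lifetime was shorter than that time.

The forecast's answer on the state at 4.0 min was: it is still moving. It gave conversion 23%, target 4.7%, over-reaction product 18.3% and 0% target when left long, on the ground that “The loss is therefore zero-order in charged solid”.

    starting material → intermediate (k = 0.0183 /s)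
    reagent + intermediate → side product B (k = 33.8 /M/s)
    solid substrate ⇌ starting material, rate k3*(cs3 - [starting material]) while solid is left; crystals form when [starting material] > cs3 (solubility = 0.00640 mM, k = 0.0316 /s)
    starting material → side product A (k = 0.0364 /s)
    target ⇌ isomer of the product (K = 0.210, k = 0.00398 /s)
    starting material + reagent → target (k = 565 /M/s)
    target → over-reaction product (k = 0.0179 /s)

The answer for zeta at 4.0 min was: it is still moving. Its conversion was 22.6%, its target 4.52% and its over-reaction product 14.7%, below the forecast's 18.3%, and its target when left long was 0%. The midpoint of that conversion came at 2.01 min, half of the time, as on a straight line. At 40.0 min, past the emptying time, the same charges stood at 100% conversion. For the neighbour flask read at 1.5 min, the emptying time gave 8.77%, and that flask gave 8.38%.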